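Readings and results were generated by integration for substances that don't exist, and the scatter is random.

The dusk run and the spring run carry the same charge of solid substrate and differ in catalyst by a factor of 1.57, so I use that pair as the zero of my scale and ask what the factor moves.

in all of them: solid substrate 0.17 M

| flask | catalyst | remark | time |
|---|---|---|---|
| dusk | 2.1 mM | run made earlier |  |
| spring | 3.3 mM | run made earlier |  |
| flask | 1.5 mM |  | 4.0 h |
- dusk (time / h: target / %, solid substrate / %): 0.500: 0.1, 97.3; 1.00: 1.5, 93.6; 1.33: 3.0, 91.6; 2.00: 4.1, 89.6; 2.50: 4.9, 86.2; 3.00: 7.2, 82.9
- spring (time / h: target / %, solid substrate / %): 0.500: 0.6, 97.2; 1.00: 1.6, 93.7; 1.33: 1.7, 91.6; 2.00: 3.5, 88.8; 2.50: 5.2, 84.9; 3.00: 6.1, 83.0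

(each reading ± 0.5 percentage points)
- given per volume of solution although it is solid: solid substrate
- at the start none of the solid substrate is in solution
- alder: doubling the amount of catalyst, all else as stated
- maple: doubling the dissolution coefficient of the solid substrate, all else as stated
- larch: doubling the solubility of the solid substrate, all else as stated
1. the target standing at 4.0 h, as a percentage of the solid substrate charged
2. the change that raises the amount of target at 4.0 h, in percent of the solid substrate charged most ("none" if none brings more than 2 percentage points) (alder / maple / larch / none)
3. amount of target at 4.0 h, in percent of the solid substrate charged, after alder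

At the last reading the solid substrate stands at 82.9% and 83.0%, and the target at 7.2% and 6.1%, a gap of 1.1 percentage points with 0.5 points of scatter on each reading and the higher target in the run with less catalyst. I therefore read no gain from catalyst, accepting that the flask's 1.5 mM lies below the span of the two runs.

What then sets the pace? The solid falls steadily, a zero-order supply as read, and the last readings give the dissolving rate per litre, 9.66 mM h⁻¹, the amount leaving the solid each hour. I take it to belong to the solution, not to the solid lying there, which one charge can't test.

How much becomes target? Between 1.00 h and 3.00 h the target in the two runs gains 4.34 mM h⁻¹ as read, about half of that supply, and carrying this line on to the flask's 4.0 h gives me 9.20%, with alder about the same. If the dissolving rate goes as coefficient times the gap to solubility, then once anything is dissolved doubling the solubility raises that rate further than doubling the coefficient does, so I choose larch.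

The forecast, above my figure, says 10.3%, larch and 10.8% after alder, holding that “Catalyst is therefore not limiting in that range”.

The flask gives 9.59%, with larch best at 9.6 points against 6.7 points for maple, and 8.48% after alder.

    solid substrate ⇌ starting material, rate k1*(cs1 - [starting material]) while solid is left; crystals form when [starting material] > cs1 (solubility = 0.0610 M, k = 0.00310 min⁻¹)
    starting material → decomposition product (k = 8.00 × 10⁻⁶ min⁻¹)
    starting material ⇌ target (K = 2.20, k = 0.00970 min⁻¹)
    target + catalyst ⇌ isomer of the product + catalyst, rate k4*[catalyst]*[target] forward; the back reaction follows from the equilibrium constant (K = 0.460, k = 0.0870 M⁻¹ min⁻¹)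
    catalyst + target → catalyst + over-reaction product (k = 1.00 M⁻¹ min⁻¹)

At 4.00 h the flask makes target 3.79 times faster than it uses it up, each step taken net, and its net dissolving up to that time comes to 21.7% of the charge beside the 22.7% my rate gives. The neighbour flask charged with 0.43 M should lose 8.99% of its larger charge at the same rate and, holding this flask's 16.3 mM of target, show 3.79%; computed, it keeps 91.4% as solid and gives 3.79%.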